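**Plan** (terpenoid numbering: ring A = C1–C5 and C10, ring B = C5–C10, C11 = benzylic CH, primed atoms = arene)
Retrosynthesis: take off the C6′ sulfate and the phenol protection, cut C9–C10 (opens ring B), then the aryl–C11 bond of an arylalkyne, then C5–C6.
Forward: a C6–C11 alkyne chain is added to 4,4-dimethylcyclohex-2-enone (ring A), the ring carbonyl is traded for an exocyclic C10=CH2, the arene is joined by Sonogashira coupling, ring B is closed last, then sulfation and desilylation.
Enabling feature: C10 of ring A is quaternary, carries a CH3 and is bonded to C9, whose exocyclic C9=C11 bond has H11 cis to C10. This is the imprint of syn H–Pd addition to a C9≡C11 arylalkyne, 6-exo insertion of a C10=CH2 methylene and hydride capture of an alkylpalladium that has no β-hydrogen.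
Stereochemistry: C8 from a rhodium/bisphosphine conjugate alkynylation and C5 from a copper/phosphoramidite conjugate addition (both catalyst-controlled); C10 and the E alkene from the key step (chair control reinforced by allylic strain; syn addition).

Key step: step 16

Remark: the target is drawn as the free aryl hydrogen sulfate; it is released from its salt in the last step and would be stored as a salt. Abbreviations: TIPS = tri(propan-2-yl)silyl, TBS = tert-butyl(dimethyl)silyl, TMS = trimethylsilyl, MOM = methoxymethyl.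

Step 1
Reactants: 1 (E)-but-2-enal; 2 ethynyltri(propan-2-yl)silane
Product: 3 (3S)-3-methyl-5-(TIPS)pent-4-ynal
Conditions: [Rh(OAc)(C2H4)2]2 (cat.), (R)-DTBM-SEGPHOS (cat.), MeOH, 40 °C
Reagents that add atoms: none
Why: Rhodium-catalysed asymmetric conjugate alkynylation of an enal, in which the bulky silyl group suppresses alkyne dimerisation; the chiral bisphosphine (antipode chosen to give 3S) should set the methyl-bearing centre that becomes C8.

Step 2
Reactants: 3 (3S)-3-methyl-5-(TIPS)pent-4-ynal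
Product: 4 (3S)-3-methyl-5-(TIPS)pent-4-yn-1-ol
Conditions: NaBH4, MeOH, 0 °C
Reagents that add atoms: none
Why: Borohydride reduction of the aldehyde should leave the silylalkyne and the stereocentre untouched.

Step 3
Reactants: 4 (3S)-3-methyl-5-(TIPS)pent-4-yn-1-ol
Product: 5 (3S)-5-iodo-3-methyl-1-(TIPS)pent-1-yne
Conditions: I2, PPh3, imidazole, CH2Cl2, 0 °C to rt
Reagents that add atoms: iodine | II
Why: Appel-type iodination through the alkoxyphosphonium ion displaces at the primary carbon only, so the stereocentre is not involved.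

Step 4
Reactants: 5 (3S)-5-iodo-3-methyl-1-(TIPS)pent-1-yne; 6 4,4-dimethylcyclohex-2-en-1-one
Product: 8 (3R)-4,4-dimethyl-3-[(3S)-3-methyl-5-(TIPS)pent-4-yn-1-yl]-1-(trimethylsilyloxy)cyclohex-1-ene, via dialkylzinc reagent 7 (not isolated)
Conditions: Et2Zn (neat), CuI (cat.), 50 °C, then vacuum; 6, Cu(OTf)2 (cat.), (S,R,R)-binaphthyl N,N-bis(1-phenylethyl)phosphoramidite (cat.), toluene, −30 °C; TMSOTf, −30 °C to rt
Reagents that add atoms: trimethylsilyl trifluoromethanesulfonate | C[Si](C)(C)OS(=O)(=O)C(F)(F)F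
Why: Iodine–zinc exchange followed by copper/phosphoramidite-catalysed asymmetric conjugate addition to a 4,4-dimethylcyclohexenone (one alkyl group of 7 is transferred); the ligand (antipode chosen to give 3R) should set C5 independently of the remote C8, and O-silylation of the zinc enolate fixes the enol double bond on the C10 side.

Step 5
Reactants: 8 the trimethylsilyl enol ether
Product: 11 (3S)-4,4-dimethyl-2-methylidene-3-[(3S)-3-methyl-5-(TIPS)pent-4-yn-1-yl]cyclohexan-1-one, via Mannich base 9 (not isolated), via ammonium iodide 10 (not isolated)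
Conditions: CH2=NMe2+ I−, CH2Cl2, rt; MeI, rt; DBU, 0 °C
Reagents that add atoms: N,N-dimethylmethyleneiminium iodide | C=[N+](C)C.[I-]
Why: Mannich reaction of the silyl enol ether with the preformed iminium salt, N-methylation and E1cB elimination should place the methylene on C10 only; C5 is not α to the carbonyl and keeps its configuration.

Step 6
Reactants: 11 the α-methylene ketone
Product: 12 (3S)-4,4-dimethyl-2-methylidene-3-[(3S)-3-methyl-5-(TIPS)pent-4-yn-1-yl]cyclohexan-1-ol (both C1 epimers)
Conditions: NaBH4, CeCl3·7H2O, MeOH, −40 °C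
Reagents that add atoms: none
Why: Luche 1,2-reduction of the enone; the new carbinol centre is inconsequential because it is removed in step 8.

Step 7
Reactants: 12 the allylic alcohol
Product: 13 methyl carbonate of 12
Conditions: ClCO2Me, pyridine, DMAP (cat.), CH2Cl2, 0 °C
Reagents that add atoms: methyl chloroformate | COC(=O)Cl
Why: Acylation of the secondary allylic alcohol gives the carbonate leaving group needed for π-allyl formation.

Step 8
Reactants: 13 the allylic methyl carbonate
Product: 14 (1S)-2,2-dimethyl-6-methylidene-1-[(3S)-3-methyl-5-(TIPS)pent-4-yn-1-yl]cyclohexane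
Conditions: Pd(OAc)2 (cat.), n-Bu3P (cat.), HCO2NH4, 1,4-dioxane, 60 °C
Reagents that add atoms: none
Why: Tsuji–Trost ionisation to the π-allylpalladium, formate exchange and decarboxylation should deliver hydride to the more substituted allyl terminus (C1), leaving the exocyclic C10=CH2 next to the untouched C5.

Step 9
Reactants: 14 the silylated enyne
Product: 15 (1S)-2,2-dimethyl-6-methylidene-1-[(3S)-3-methylpent-4-yn-1-yl]cyclohexane
Conditions: TBAF, THF, 0 °C to rt
Reagents that add atoms: none
Why: Fluoride-induced C–Si cleavage of the alkynylsilane should free the terminal alkyne without touching the alkene or either stereocentre.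

Step 10
Reactants: 16 3,4-dihydroxybenzaldehyde
Product: 17 3,4-bis(TBS-oxy)benzaldehyde
Conditions: TBSCl, imidazole, DMF, rt
Reagents that add atoms: tert-butyl(chloro)dimethylsilane | CC(C)(C)[Si](C)(C)Cl
Why: Standard silylation of both catechol hydroxyls installs the fluoride-labile groups that must outlast the sulfation.

Step 11
Reactants: 17 3,4-bis(TBS-oxy)benzaldehyde
Product: 19 3,4-bis(TBS-oxy)phenol, via aryl formate 18 (not isolated)
Conditions: mCPBA, CH2Cl2, rt; then Et3N (cat.), MeOH, 0 °C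
Reagents that add atoms: 3-chloroperbenzoic acid | OOC(=O)c1cccc(Cl)c1
Why: Baeyer–Villiger (Dakin-type) oxidation with aryl migration favoured by the para silyloxy group, then mild methanolysis of the formate, should give the phenol that becomes the C6′ oxygen.

Step 12
Reactants: 19 3,4-bis(TBS-oxy)phenol
Product: 20 4,5-bis(TBS-oxy)-2-iodophenol
Conditions: NIS, MeCN, 0 °C
Reagents that add atoms: N-iodosuccinimide | O=C1CCC(=O)N1I
Why: Electrophilic iodination should go to the unhindered ortho position (also para to a silyloxy group); the iodine is the later coupling handle and blocks this site for step 13.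

Step 13
Reactants: 20 4,5-bis(TBS-oxy)-2-iodophenol
Product: 21 2-hydroxy-3-iodo-5,6-bis(TBS-oxy)benzaldehyde
Conditions: MgCl2, Et3N, (CH2O)n, MeCN, reflux
Reagents that add atoms: formaldehyde (as paraformaldehyde) | C=O
Why: Magnesium phenoxide-directed ortho-formylation can only reach the remaining ortho carbon between OH and OTBS, a second formaldehyde acting as hydride acceptor.

Step 14
Reactants: 21 2-hydroxy-3-iodo-5,6-bis(TBS-oxy)benzaldehyde
Product: 22 3-iodo-2-(methoxymethoxy)-5,6-bis(TBS-oxy)benzaldehyde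
Conditions: MOMCl, i-Pr2NEt, CH2Cl2, 0 °C to rt
Reagents that add atoms: chloromethyl methyl ether | COCCl
Why: O-alkylation marks the future sulfate oxygen with a group orthogonal to the silyl ethers and keeps it from adding to the alkyne in steps 15 and 16.

Step 15
Reactants: 15 the terminal alkyne; 22 the aryl iodide
Product: 23 3-{(3S)-5-[(1S)-2,2-dimethyl-6-methylidenecyclohexyl]-3-methylpent-1-yn-1-yl}-2-(methoxymethoxy)-5,6-bis(TBS-oxy)benzaldehyde
Conditions: PdCl2(PPh3)2 (cat.), CuI (cat.), Et3N, THF, 40 °C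
Reagents that add atoms: none
Why: Sonogashira coupling of the aryl iodide with the terminal alkyne should tolerate the aldehyde, silyl ethers and 1,1-disubstituted alkene, the protected ortho oxygen ruling out benzofuran formation.

Step 16
Reactants: 23 the 1,7-enyne
Product: 24 2-(methoxymethoxy)-3-{(E)-[(2S,4aS,8aS)-2,5,5,8a-tetramethyloctahydronaphthalen-1(2H)-ylidene]methyl}-5,6-bis(TBS-oxy)benzaldehyde (5S,8S,10S in terpenoid numbering)
Conditions: Pd2(dba)3·CHCl3 (cat.), P(o-tol)3 (cat.), AcOH, Et3SiH (slow addition), toluene, 60 °C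
Reagents that add atoms: none
Why: Zerovalent palladium and AcOH form a palladium hydride that adds syn across C9≡C11 with palladium on C9 (directed by the tethered alkene), the alkenylpalladium inserts the exocyclic C10=CH2 of ring A, and the resulting primary alkylpalladium, which has no β-hydrogen because C10 has become quaternary, is reduced by Et3SiH so that the former methylene ends as the C10 methyl. The closest known reaction type is the palladium hydride (carboxylic acid/silane) reductive cyclisation of 1,6- and 1,7-enynes to methyl-substituted alkylidenecycloalkanes. Ring B is closed in the 6-exo-trig mode at the internal carbon of the 1,1-disubstituted alkene; the 7-endo alternative would place palladium on a tertiary carbon and is not expected. C10, the only new stereocentre, is set by the substrate: ring A should react as a chair with the C5 chain equatorial and C9 arriving on the face of C10 remote from the axial C4 methyl, so the CH2–Pd arm becomes the axial methyl trans to H5, while allylic 1,3-strain with the C11 aryl group holds H8 in the alkene plane and the C8 methyl axial on the same face, a chair–chair arrangement the (5S,8S) substrate can adopt without conflict. The step also needs the E alkene, which follows from syn H–Pd addition and retention on insertion (H11 cis to C10, aryl cis to C8), and needs insertion to outrun direct reduction of the alkenylpalladium, which the six-membered closure and slow silane addition favour.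

Step 17
Reactants: 24 the MOM-protected decalin
Product: 26 2-hydroxy-3-{(E)-[(2S,4aS,8aS)-2,5,5,8a-tetramethyloctahydronaphthalen-1(2H)-ylidene]methyl}-5,6-bis(TBS-oxy)benzaldehyde, via aryl trimethylsilyl ether 25 (not isolated)
Conditions: TMSOTf, 2,2′-bipyridyl, CH2Cl2, 0 °C; then H2O
Reagents that add atoms: none
Why: Silyl triflate/bipyridyl cleavage of an aromatic MOM ether runs through the aryl TMS ether without free Brønsted acid, which should spare the aryl TBS ethers and avoid acid-induced attack of the freed phenol on the styrene.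

Step 18
Reactants: 26 the free C6′ phenol
Product: 27 pyridinium 2-formyl-3,4-bis(TBS-oxy)-6-{(E)-[(2S,4aS,8aS)-2,5,5,8a-tetramethyloctahydronaphthalen-1(2H)-ylidene]methyl}phenyl sulfate
Conditions: SO3·pyridine, pyridine, 40 °C
Reagents that add atoms: sulfur trioxide–pyridine complex | [O-]S(=O)(=O)[n+]1ccccc1
Why: O-sulfation of the only free phenol with the sulfur trioxide amine complex; the catechol oxygens are silylated, so regiochemistry is fixed by protection.

Step 19
Reactants: 27 the pyridinium aryl sulfate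
Product: 28 2-formyl-3,4-dihydroxy-6-{(E)-[(2S,4aS,8aS)-2,5,5,8a-tetramethyloctahydronaphthalen-1(2H)-ylidene]methyl}phenyl hydrogen sulfate (target)
Conditions: KHF2, MeOH, rt; then cation-exchange resin (H+ form), 0 °C
Reagents that add atoms: none
Why: Bifluoride cleaves phenolic silyl ethers under near-neutral conditions that an aryl sulfate monoester should survive, and brief proton exchange gives the acid form drawn.

**Compound list**
1 | (E)-but-2-enal | C/C=C/C=O | starting material
2 | ethynyltri(propan-2-yl)silane | C#C[Si](C(C)C)(C(C)C)C(C)C | starting material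
3 | (3S)-3-methyl-5-(TIPS)pent-4-ynal | C[C@H](C#C[Si](C(C)C)(C(C)C)C(C)C)CC=O | intermediate
4 | (3S)-3-methyl-5-(TIPS)pent-4-yn-1-ol | C[C@H](C#C[Si](C(C)C)(C(C)C)C(C)C)CCO | intermediate
5 | (3S)-5-iodo-3-methyl-1-(TIPS)pent-1-yne | C[C@H](C#C[Si](C(C)C)(C(C)C)C(C)C)CCI | intermediate
6 | 4,4-dimethylcyclohex-2-en-1-one | O=C1C=CC(C)(C)CC1 | starting material
7 | bis[(3S)-3-methyl-5-(TIPS)pent-4-yn-1-yl]zinc | C[C@H](C#C[Si](C(C)C)(C(C)C)C(C)C)CC[Zn]CC[C@H](C)C#C[Si](C(C)C)(C(C)C)C(C)C | intermediate (not isolated)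
8 | (3R)-4,4-dimethyl-3-[(3S)-3-methyl-5-(TIPS)pent-4-yn-1-yl]-1-(trimethylsilyloxy)cyclohex-1-ene | C[C@H](C#C[Si](C(C)C)(C(C)C)C(C)C)CC[C@H]1C(C)(C)CCC(O[Si](C)(C)C)=C1 | intermediate
9 | (3R)-2-[(dimethylamino)methyl]-4,4-dimethyl-3-[(3S)-3-methyl-5-(TIPS)pent-4-yn-1-yl]cyclohexan-1-one (C2 epimers) | C[C@H](C#C[Si](C(C)C)(C(C)C)C(C)C)CC[C@H]1C(C)(C)CCC(=O)C1CN(C)C | intermediate (not isolated)
10 | N,N,N-trimethylammonium iodide derived from 9 | C[C@H](C#C[Si](C(C)C)(C(C)C)C(C)C)CC[C@H]1C(C)(C)CCC(=O)C1C[N+](C)(C)C.[I-] | intermediate (not isolated)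
11 | (3S)-4,4-dimethyl-2-methylidene-3-[(3S)-3-methyl-5-(TIPS)pent-4-yn-1-yl]cyclohexan-1-one | C[C@H](C#C[Si](C(C)C)(C(C)C)C(C)C)CC[C@H]1C(C)(C)CCC(=O)C1=C | intermediate
12 | (3S)-4,4-dimethyl-2-methylidene-3-[(3S)-3-methyl-5-(TIPS)pent-4-yn-1-yl]cyclohexan-1-ol (C1 epimers) | C[C@H](C#C[Si](C(C)C)(C(C)C)C(C)C)CC[C@H]1C(C)(C)CCC(O)C1=C | intermediate
13 | methyl carbonate of 12 | C[C@H](C#C[Si](C(C)C)(C(C)C)C(C)C)CC[C@H]1C(C)(C)CCC(OC(=O)OC)C1=C | intermediate
14 | (1S)-2,2-dimethyl-6-methylidene-1-[(3S)-3-methyl-5-(TIPS)pent-4-yn-1-yl]cyclohexane | C[C@H](C#C[Si](C(C)C)(C(C)C)C(C)C)CC[C@H]1C(C)(C)CCCC1=C | intermediate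
15 | (1S)-2,2-dimethyl-6-methylidene-1-[(3S)-3-methylpent-4-yn-1-yl]cyclohexane | C[C@H](C#C)CC[C@H]1C(C)(C)CCCC1=C | intermediate
16 | 3,4-dihydroxybenzaldehyde | O=Cc1ccc(O)c(O)c1 | starting material
17 | 3,4-bis(TBS-oxy)benzaldehyde | O=Cc1ccc(O[Si](C)(C)C(C)(C)C)c(O[Si](C)(C)C(C)(C)C)c1 | intermediate
18 | 3,4-bis(TBS-oxy)phenyl formate | O=COc1ccc(O[Si](C)(C)C(C)(C)C)c(O[Si](C)(C)C(C)(C)C)c1 | intermediate (not isolated)
19 | 3,4-bis(TBS-oxy)phenol | Oc1ccc(O[Si](C)(C)C(C)(C)C)c(O[Si](C)(C)C(C)(C)C)c1 | intermediate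
20 | 4,5-bis(TBS-oxy)-2-iodophenol | Oc1cc(O[Si](C)(C)C(C)(C)C)c(O[Si](C)(C)C(C)(C)C)cc1I | intermediate
21 | 2-hydroxy-3-iodo-5,6-bis(TBS-oxy)benzaldehyde | O=Cc1c(O)c(I)cc(O[Si](C)(C)C(C)(C)C)c1O[Si](C)(C)C(C)(C)C | intermediate
22 | 3-iodo-2-(methoxymethoxy)-5,6-bis(TBS-oxy)benzaldehyde | O=Cc1c(OCOC)c(I)cc(O[Si](C)(C)C(C)(C)C)c1O[Si](C)(C)C(C)(C)C | intermediate
23 | 3-{(3S)-5-[(1S)-2,2-dimethyl-6-methylidenecyclohexyl]-3-methylpent-1-yn-1-yl}-2-(methoxymethoxy)-5,6-bis(TBS-oxy)benzaldehyde | C[C@H](C#Cc1cc(O[Si](C)(C)C(C)(C)C)c(O[Si](C)(C)C(C)(C)C)c(C=O)c1OCOC)CC[C@H]1C(C)(C)CCCC1=C | intermediate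
24 | 2-(methoxymethoxy)-3-{(E)-[(2S,4aS,8aS)-2,5,5,8a-tetramethyloctahydronaphthalen-1(2H)-ylidene]methyl}-5,6-bis(TBS-oxy)benzaldehyde | C[C@H]1CC[C@H]2C(C)(C)CCC[C@]2(C)/C1=C/c1cc(O[Si](C)(C)C(C)(C)C)c(O[Si](C)(C)C(C)(C)C)c(C=O)c1OCOC | intermediate
25 | aryl trimethylsilyl ether corresponding to 24 (OTMS in place of OMOM) | C[C@H]1CC[C@H]2C(C)(C)CCC[C@]2(C)/C1=C/c1cc(O[Si](C)(C)C(C)(C)C)c(O[Si](C)(C)C(C)(C)C)c(C=O)c1O[Si](C)(C)C | intermediate (not isolated)
26 | 2-hydroxy-3-{(E)-[(2S,4aS,8aS)-2,5,5,8a-tetramethyloctahydronaphthalen-1(2H)-ylidene]methyl}-5,6-bis(TBS-oxy)benzaldehyde | C[C@H]1CC[C@H]2C(C)(C)CCC[C@]2(C)/C1=C/c1cc(O[Si](C)(C)C(C)(C)C)c(O[Si](C)(C)C(C)(C)C)c(C=O)c1O | intermediate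
27 | pyridinium 2-formyl-3,4-bis(TBS-oxy)-6-{(E)-[(2S,4aS,8aS)-2,5,5,8a-tetramethyloctahydronaphthalen-1(2H)-ylidene]methyl}phenyl sulfate | C[C@H]1CC[C@H]2C(C)(C)CCC[C@]2(C)/C1=C/c1cc(O[Si](C)(C)C(C)(C)C)c(O[Si](C)(C)C(C)(C)C)c(C=O)c1OS(=O)(=O)[O-].c1cc[nH+]cc1 | intermediate
28 | 2-formyl-3,4-dihydroxy-6-{(E)-[(2S,4aS,8aS)-2,5,5,8a-tetramethyloctahydronaphthalen-1(2H)-ylidene]methyl}phenyl hydrogen sulfate | C[C@H]1CC[C@H]2C(C)(C)CCC[C@]2(C)/C1=C/c1cc(O)c(O)c(C=O)c1OS(=O)(=O)O | target

**Step count and risks**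
Total steps: 19. Longest linear sequence: 14 (steps 1–9 and 15–19); the arene branch (steps 10–14) joins at step 15.

Step 16. The alkenylpalladium may be reduced by the silane before it inserts into the hindered methylene, the exocyclic alkene may isomerise into the ring under palladium hydride, or the two faces of C10 may be poorly discriminated. The fallback sets out from 23 and closes the same bond by a radical path. Fe(acac)3/PhSiH3 in EtOH at 60 °C transfers a hydrogen atom to the exocyclic methylene, and the tertiary C10 radical closes ring B 6-exo-dig onto C9 of the arylalkyne. The aryl-stabilised alkenyl radical is reduced to 24 together with the (Z)-alkene isomer of 24 F1. The mixture is equilibrated to the less strained E isomer with catalytic PhSSPh under visible light, and the route is rejoined at 24.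

Step 4. Iodine–zinc exchange may be incomplete, alkyl transfer to the β-carbon next to the gem-dimethyl group may be slow, and enantioface selection or the enolate regiochemistry may erode. The fallback sets out from 5 (with 6) and sets C5 by asymmetric hydride delivery instead of asymmetric alkyl transfer. Compound 5 is converted with Mg into [(3S)-3-methyl-5-(TIPS)pent-4-yn-1-yl]magnesium iodide F2, which adds to 6 under CuI catalysis with TMSCl to give the silyl enol ether as a mixture of ring epimers F3. Saegusa–Ito oxidation (Pd(OAc)2, MeCN) gives the β-substituted enone 4,4-dimethyl-3-[(3S)-3-methyl-5-(TIPS)pent-4-yn-1-yl]cyclohex-2-en-1-one F4. Enantioselective copper hydride conjugate reduction (Cu(OAc)2, DTBM-SEGPHOS antipode as required, Ph2SiH2, toluene) then leaves the (3R)-diphenylsilyl enol ether F5. This is taken through the conditions of step 5 in place of 8, and the route is rejoined at 11.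

Step 17. The aryl silyl ethers may be lost during acetal cleavage, or the freed phenol may add to the styrene under Lewis acid activation. The fallback sets out from 21 and replaces the acetal by an ester that is removed by neutral solvolysis. Compound 21 is acetylated (Ac2O, pyridine) to 2-formyl-6-iodo-3,4-bis(TBS-oxy)phenyl acetate F6, coupled with 15 under the conditions of step 15 to the acetate-protected enyne F7, and cyclised under the conditions of step 16 to the acetate-protected decalin F8. The phenolic acetate is then cleaved with NH4OAc in aqueous MeOH at rt, and the route is rejoined at 26.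

**Further compounds**
F1 | step 16 | (Z)-alkene isomer of 24 | C[C@H]1CC[C@H]2C(C)(C)CCC[C@]2(C)/C1=C\c1cc(O[Si](C)(C)C(C)(C)C)c(O[Si](C)(C)C(C)(C)C)c(C=O)c1OCOC
F2 | step 4 | [(3S)-3-methyl-5-(TIPS)pent-4-yn-1-yl]magnesium iodide | C[C@H](C#C[Si](C(C)C)(C(C)C)C(C)C)CC[Mg]I
F3 | step 4 | 4,4-dimethyl-3-[(3S)-3-methyl-5-(TIPS)pent-4-yn-1-yl]-1-(trimethylsilyloxy)cyclohex-1-ene (both ring epimers) | C[C@H](C#C[Si](C(C)C)(C(C)C)C(C)C)CCC1C(C)(C)CCC(O[Si](C)(C)C)=C1
F4 | step 4 | 4,4-dimethyl-3-[(3S)-3-methyl-5-(TIPS)pent-4-yn-1-yl]cyclohex-2-en-1-one | C[C@H](C#C[Si](C(C)C)(C(C)C)C(C)C)CCC1=CC(=O)CCC1(C)C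
F5 | step 4 | (3R)-1-(diphenylsilyloxy)-4,4-dimethyl-3-[(3S)-3-methyl-5-(TIPS)pent-4-yn-1-yl]cyclohex-1-ene | C[C@H](C#C[Si](C(C)C)(C(C)C)C(C)C)CC[C@H]1C(C)(C)CCC(O[SiH](c2ccccc2)c2ccccc2)=C1
F6 | step 17 | 2-formyl-6-iodo-3,4-bis(TBS-oxy)phenyl acetate | O=Cc1c(OC(C)=O)c(I)cc(O[Si](C)(C)C(C)(C)C)c1O[Si](C)(C)C(C)(C)C
F7 | step 17 | 6-{(3S)-5-[(1S)-2,2-dimethyl-6-methylidenecyclohexyl]-3-methylpent-1-yn-1-yl}-2-formyl-3,4-bis(TBS-oxy)phenyl acetate | C[C@H](C#Cc1cc(O[Si](C)(C)C(C)(C)C)c(O[Si](C)(C)C(C)(C)C)c(C=O)c1OC(C)=O)CC[C@H]1C(C)(C)CCCC1=C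
F8 | step 17 | 2-formyl-3,4-bis(TBS-oxy)-6-{(E)-[(2S,4aS,8aS)-2,5,5,8a-tetramethyloctahydronaphthalen-1(2H)-ylidene]methyl}phenyl acetate | C[C@H]1CC[C@H]2C(C)(C)CCC[C@]2(C)/C1=C/c1cc(O[Si](C)(C)C(C)(C)C)c(O[Si](C)(C)C(C)(C)C)c(C=O)c1OC(C)=O
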